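**Plan**

- The target is a 2,4-dihydroxy-6-alkylbenzoic acid; the retrosynthesis first removes the carboxyl carbon from C1 (formylation, then oxidation) and the O-ethyl group of a resorcinol monoethyl ether.
- Enabling feature: in the benzene ring the run C2(OH)–C1–C6(chain)–C5 is the four-carbon unit of a 3-alkylcyclobut-2-enone and the pair C3–C4(O) is ethoxyacetylene. Ring bonds C2–C3 and C4–C5 are therefore cut, while C1–C2 opens and re-forms in the same cascade.
- The cyclobutenone is traced to a terminal alkyne plus dichloroketene, the alkyne to acetylide plus a terminal epoxide (bond C1'–C6), and the C13 chain to (S)-propylene oxide plus dec-9-enylmagnesium bromide (bond C10'–C11').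
- Forward order: chain, second carbinol centre, alkyne, diacetate, four-membered ring, then the arene (the only ring of the target) by benzannulation, then O-de-ethylation, C1 formylation and oxidation.
- Stereochemistry: C12' comes from (S)-propylene oxide; C2' from hydrolytic kinetic resolution of the terminal epoxide with the (S,S)-cobalt salen catalyst; neither centre takes part in any later bond change.

Key step: step 8

Remark: ring atoms are numbered as in the benzoic acid (C1 bears CO2H, C2 and C4 the hydroxyls, C6 the chain); the chain is numbered C1'–C13' from the benzylic carbon.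

**Route**

Step 1
Reactants: 1 (S)-propylene oxide [(2S)-2-methyloxirane]; 2 10-bromodec-1-ene
Product: 4 (2S)-tridec-12-en-2-ol, via dec-9-enylmagnesium bromide 3 (not isolated)
Conditions: 2, Mg, THF, rt → 45 °C; then CuI (10 mol%), 1, –30 → 0 °C; 1 M HCl
Reagents that add atoms: none
Why: Copper-catalysed Grignard opening of a terminal epoxide is an SN2 attack at the unsubstituted CH2, so the C–O stereocentre of 1 is carried over unchanged as the (S)-carbinol that becomes C12'.

Step 2
Reactants: 4 (2S)-tridec-12-en-2-ol
Product: 5 (2S)-11-(oxiran-2-yl)undecan-2-ol (both oxirane epimers)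
Conditions: mCPBA, NaHCO3, CH2Cl2, 0 °C → rt
Reagents that add atoms: mCPBA (3-chloroperoxybenzoic acid), O=C(OO)c1cccc(Cl)c1
Why: Prilezhaev epoxidation of the isolated terminal alkene tolerates the remote free hydroxyl and, lacking any facial bias, should give the two oxirane epimers in about equal amounts for resolution in the next step.

Step 3
Reactants: 5 (2S)-11-(oxiran-2-yl)undecan-2-ol (both oxirane epimers)
Product: 6 (2S)-11-[(2S)-oxiran-2-yl]undecan-2-ol
Conditions: (S,S)-Co(salen)(OAc) (0.5 mol%; salen = N,N'-bis(3,5-di-tert-butylsalicylidene)cyclohexane-1,2-diaminate, trivalent cobalt), H2O (0.55 equiv), THF, 0 °C → rt; chromatography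
Reagents that add atoms: none
Why: In the Jacobsen hydrolytic kinetic resolution the (S,S)-catalyst hydrates the (R)-oxirane epimer to a polar triol and leaves the (S)-oxirane, so the future C2' is fixed by the catalyst alone, and the distant secondary hydroxyl is no better a nucleophile than the diol every such resolution already contains.

Step 4
Reactants: 6 (2S)-11-[(2S)-oxiran-2-yl]undecan-2-ol
Product: 7 (2S,12S)-pentadec-14-yne-2,12-diol
Conditions: LiC≡CH·H2NCH2CH2NH2 (3 equiv), DMSO, 0 °C → rt; then H2O
Reagents that add atoms: lithium acetylide–ethylenediamine complex, [Li+].[C-]#C.NCCN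
Why: SN2 opening of the terminal epoxide by lithium acetylide at the CH2 terminus gives the homopropargylic alcohol without touching the C–O stereocentre, the extra acetylide covering the free hydroxyl.

Step 5
Reactants: 7 (2S,12S)-pentadec-14-yne-2,12-diol
Product: 8 (2S,12S)-pentadec-14-yne-2,12-diyl diacetate
Conditions: Ac2O, pyridine, DMAP (cat.), CH2Cl2, 0 °C → rt
Reagents that add atoms: acetic anhydride, CC(=O)OC(C)=O
Why: DMAP-catalysed acylation of both secondary alcohols installs the two acetates of the target with retention at both carbinol carbons, before any phenol exists to compete.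

Step 6
Reactants: 8 (2S,12S)-pentadec-14-yne-2,12-diyl diacetate; 9 trichloroacetyl chloride
Product: 11 (2S,12S)-1-(4,4-dichloro-3-oxocyclobut-1-en-1-yl)tridecane-2,12-diyl diacetate, via dichloroketene 10 (not isolated)
Conditions: Zn–Cu couple, Et2O/DME, rt, slow addition of 9
Reagents that add atoms: none
Why: In the (2+2) cycloaddition of a terminal alkyne with dichloroketene (made by zinc dechlorination of 9) the ketene carbonyl carbon bonds to the terminal CH, giving the 3-substituted 4,4-dichlorocyclobutenone, while DME sequesters ZnCl2 and the esters stay inert.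

Step 7
Reactants: 11 (2S,12S)-1-(4,4-dichloro-3-oxocyclobut-1-en-1-yl)tridecane-2,12-diyl diacetate
Product: 12 (2S,12S)-1-(3-oxocyclobut-1-en-1-yl)tridecane-2,12-diyl diacetate
Conditions: Zn dust, AcOH, TMEDA, EtOH, 0 °C → rt
Reagents that add atoms: none
Why: Zinc reduction of the α,α-dichloro ketone, buffered by AcOH/TMEDA, removes both chlorines through zinc enolates without opening the strained enone or cleaving the acetates.

Step 8
Reactants: 12 (2S,12S)-1-(3-oxocyclobut-1-en-1-yl)tridecane-2,12-diyl diacetate; 13 ethoxyacetylene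
Product: 18 (2S,12S)-1-(3-ethoxy-5-hydroxyphenyl)tridecane-2,12-diyl diacetate, via vinylketene 14 (not isolated), via 4-alkenyl-3-ethoxycyclobutenone 15 (not isolated), via dienylketene 16 (not isolated), via cyclohexadienone tautomer 17 (not isolated)
Conditions: 13 (3 equiv), toluene (0.1 M), 80 °C, sealed tube, Ar
Reagents that add atoms: none
Why: At 80 °C cyclobutenone 12 undergoes four-electron conrotatory electrocyclic opening to vinylketene 14, whose ketene C=C adds ethoxyacetylene in a (2+2) cycloaddition to give 15 (new bonds C2–C3 and C4–C5 of the later arene), and 15 opens reversibly in a second four-electron step to dienylketene 16. Six-electron disrotatory electrocyclization of 16 joins the ketene carbon to the terminal CH2 (re-forming C1–C2) and closes the six-membered carbocycle as cyclohexadienone 17, which tautomerises to phenol 18; this pericyclic closure is the only ring-forming event. The closest known reaction type is the Danheiser benzannulation of 3-alkylcyclobutenones with alkoxyacetylenes, which gives 5-alkylresorcinol monoethers. No stereocentre is created (the sp3 ring carbon of 15 is lost on opening), and the two acetoxy-bearing centres lie away from every bond change under neutral thermal conditions. The step needs regioselectivity in the (2+2) addition, secured by the polarisation of the ynol ether (its nucleophilic CH carbon attacks the ketene carbonyl carbon, placing OEt meta to the new OH), and it needs the ketene to be trapped by the alkyne and not by the product phenol, secured by the excess of electron-rich alkyne and moderate dilution.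

Step 9
Reactants: 18 (2S,12S)-1-(3-ethoxy-5-hydroxyphenyl)tridecane-2,12-diyl diacetate
Product: 19 (2S,12S)-1-(3,5-dihydroxyphenyl)tridecane-2,12-diyl diacetate
Conditions: BBr3 (4 equiv), CH2Cl2, –78 → 0 °C; then ice-water
Reagents that add atoms: none
Why: In this BBr3 ether cleavage bromide dealkylates the aryl ethyl ether–borane adduct at the primary ethyl carbon, while the secondary acetates should only be complexed at low temperature and released on aqueous work-up.

Step 10
Reactants: 19 (2S,12S)-1-(3,5-dihydroxyphenyl)tridecane-2,12-diyl diacetate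
Product: 21 (2S,12S)-1-(2-formyl-3,5-dihydroxyphenyl)tridecane-2,12-diyl diacetate, via aryl iminium chloride 20 (not isolated)
Conditions: POCl3 (1.5 equiv), DMF, 0 °C → rt; then H2O, rt
Reagents that add atoms: N,N-dimethylformamide, CN(C)C=O; water, O
Why: Vilsmeier–Haack formylation of a 5-alkylresorcinol goes to the position ortho to one hydroxyl and para to the other (the two such sites are equivalent by the local symmetry of the ring) rather than to the carbon between the hydroxyls, and hydrolysis of iminium salt 20 gives the salicylaldehyde.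

Step 11
Reactants: 21 (2S,12S)-1-(2-formyl-3,5-dihydroxyphenyl)tridecane-2,12-diyl diacetate
Product: 22 2-[(2S,12S)-2,12-diacetoxytridecyl]-4,6-dihydroxybenzoic acid (CNP0203944.2)
Conditions: NaClO2, NaH2PO4, 2-methylbut-2-ene (excess), t-BuOH/THF/H2O, 0 °C → rt; work-up and purification without heating
Reagents that add atoms: sodium chlorite, [Na+].[O-]Cl=O
Why: Pinnick (Lindgren) oxidation takes the aldehyde to the acid at buffered pH, with 2-methylbut-2-ene intercepting HOCl before it can chlorinate the electron-rich ring and with no effect on the acetates or stereocentres.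

**Compound list**

1 | (S)-propylene oxide, (2S)-2-methyloxirane | C[C@H]1CO1 | starting material
2 | 10-bromodec-1-ene | C=CCCCCCCCCBr | starting material
3 | dec-9-enylmagnesium bromide | C=CCCCCCCCC[Mg]Br | intermediate (not isolated)
4 | (2S)-tridec-12-en-2-ol | C=CCCCCCCCCC[C@H](C)O | intermediate
5 | (2S)-11-(oxiran-2-yl)undecan-2-ol, both oxirane epimers | O1CC1CCCCCCCCC[C@H](C)O | intermediate
6 | (2S)-11-[(2S)-oxiran-2-yl]undecan-2-ol | O1C[C@@H]1CCCCCCCCC[C@H](C)O | intermediate
7 | (2S,12S)-pentadec-14-yne-2,12-diol | O[C@@H](CCCCCCCCC[C@H](C)O)CC#C | intermediate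
8 | (2S,12S)-pentadec-14-yne-2,12-diyl diacetate | CC(=O)O[C@@H](CCCCCCCCC[C@H](C)OC(C)=O)CC#C | intermediate
9 | trichloroacetyl chloride | O=C(Cl)C(Cl)(Cl)Cl | starting material
10 | dichloroketene | O=C=C(Cl)Cl | intermediate (not isolated)
11 | (2S,12S)-1-(4,4-dichloro-3-oxocyclobut-1-en-1-yl)tridecane-2,12-diyl diacetate | CC(=O)O[C@@H](CCCCCCCCC[C@H](C)OC(C)=O)CC1=CC(=O)C1(Cl)Cl | intermediate
12 | (2S,12S)-1-(3-oxocyclobut-1-en-1-yl)tridecane-2,12-diyl diacetate | CC(=O)O[C@@H](CCCCCCCCC[C@H](C)OC(C)=O)CC1=CC(=O)C1 | intermediate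
13 | ethoxyacetylene (ethoxyethyne) | CCOC#C | starting material
14 | 3-[(2S,12S)-2,12-diacetoxytridecyl]buta-1,3-dien-1-one (vinylketene) | CC(=O)O[C@@H](CCCCCCCCC[C@H](C)OC(C)=O)CC(=C)C=C=O | intermediate (not isolated)
15 | 4-[(4S,14S)-4,14-diacetoxypentadec-1-en-2-yl]-3-ethoxycyclobut-2-en-1-one (ring CH epimers) | CC(=O)O[C@@H](CCCCCCCCC[C@H](C)OC(C)=O)CC(=C)C1C(=O)C=C1OCC | intermediate (not isolated)
16 | (3E)-5-[(2S,12S)-2,12-diacetoxytridecyl]-3-ethoxyhexa-1,3,5-trien-1-one (dienylketene) | CC(=O)O[C@@H](CCCCCCCCC[C@H](C)OC(C)=O)CC(=C)/C=C(OCC)\C=C=O | intermediate (not isolated)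
17 | 5-[(2S,12S)-2,12-diacetoxytridecyl]-3-ethoxycyclohexa-2,4-dien-1-one | CC(=O)O[C@@H](CCCCCCCCC[C@H](C)OC(C)=O)CC1=CC(OCC)=CC(=O)C1 | intermediate (not isolated)
18 | (2S,12S)-1-(3-ethoxy-5-hydroxyphenyl)tridecane-2,12-diyl diacetate | CC(=O)O[C@@H](CCCCCCCCC[C@H](C)OC(C)=O)Cc1cc(O)cc(OCC)c1 | intermediate
19 | (2S,12S)-1-(3,5-dihydroxyphenyl)tridecane-2,12-diyl diacetate | CC(=O)O[C@@H](CCCCCCCCC[C@H](C)OC(C)=O)Cc1cc(O)cc(O)c1 | intermediate
20 | N-{[2-((2S,12S)-2,12-diacetoxytridecyl)-4,6-dihydroxyphenyl]methylidene}-N-methylmethanaminium chloride | CC(=O)O[C@@H](CCCCCCCCC[C@H](C)OC(C)=O)Cc1cc(O)cc(O)c1C=[N+](C)C.[Cl-] | intermediate (not isolated)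
21 | (2S,12S)-1-(2-formyl-3,5-dihydroxyphenyl)tridecane-2,12-diyl diacetate | CC(=O)O[C@@H](CCCCCCCCC[C@H](C)OC(C)=O)Cc1cc(O)cc(O)c1C=O | intermediate
22 | 2-[(2S,12S)-2,12-diacetoxytridecyl]-4,6-dihydroxybenzoic acid | CC(=O)O[C@@H](CCCCCCCCC[C@H](C)OC(C)=O)Cc1cc(O)cc(O)c1C(=O)O | target

**Count and risks**

Total step count: 11. Longest linear sequence: 11 steps (from 1 and 2 to 22).

Steps most likely to fail:

1. Step 8. The vinylketene may be captured by the phenol that the reaction itself produces, giving aryl esters that cannot be saponified without losing the side-chain acetates, and the ynol ether may lose ethylene thermally before it is consumed. Fallback: the arene is brought in preformed. Setting out from epoxide 6, copper-catalysed opening at the CH2 terminus with [3,5-bis(benzyloxy)phenyl]magnesium bromide F1 (from commercial 1,3-bis(benzyloxy)-5-bromobenzene and Mg in THF; 2.5 equiv, CuI 10 mol%, –20 °C, the first equivalent being spent on the free hydroxyl) should give (2S,12S)-1-[3,5-bis(benzyloxy)phenyl]tridecane-2,12-diol F2. Acetylation (Ac2O, pyridine, DMAP) gives (2S,12S)-1-[3,5-bis(benzyloxy)phenyl]tridecane-2,12-diyl diacetate F3, and hydrogenolysis of both benzyl ethers (H2, Pd/C, EtOAc) comes back to the route at 19.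

2. Step 9. The ether cleavage may stall at the temperatures that spare esters, and warming may erode the secondary acetates by acyl cleavage or bromide substitution. Fallback: the esters are taken off before the Lewis acid is used and put back afterwards. Setting out from 18, K2CO3 in MeOH removes both acetates to give (2S,12S)-1-(3-ethoxy-5-hydroxyphenyl)tridecane-2,12-diol F4. With no ester present, excess BBr3 in CH2Cl2 can be taken from –78 °C to rt (the secondary alcohols are held as borate esters and return on hydrolysis) to give (2S,12S)-1-(3,5-dihydroxyphenyl)tridecane-2,12-diol F5. Exhaustive acetylation (Ac2O, pyridine, DMAP) gives 5-[(2S,12S)-2,12-diacetoxytridecyl]-1,3-phenylene diacetate F6, whose two aryl acetates are removed selectively by aminolysis with pyrrolidine (CH2Cl2, 0 °C → rt; alkyl acetates are inert), coming back to the route at 19.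

3. Step 11. Hypochlorous acid may chlorinate the free resorcinol ring faster than it is scavenged, the hydrogen-bonded ortho-hydroxy aldehyde may oxidise sluggishly, and the product acid may decarboxylate during isolation. Fallback: the phenols are masked for the oxidation. Setting out from 21, benzylation (BnBr, K2CO3, DMF, 50 °C) gives (2S,12S)-1-[3,5-bis(benzyloxy)-2-formylphenyl]tridecane-2,12-diyl diacetate F7. Pinnick oxidation under the conditions of step 11 gives 2,4-bis(benzyloxy)-6-[(2S,12S)-2,12-diacetoxytridecyl]benzoic acid F8, and hydrogenolysis (H2, Pd/C, EtOAc, rt) comes back to the route at 22.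

**Further compounds**

F1 | step 8 | [3,5-bis(benzyloxy)phenyl]magnesium bromide | Br[Mg]c1cc(OCc2ccccc2)cc(OCc2ccccc2)c1
F2 | step 8 | (2S,12S)-1-[3,5-bis(benzyloxy)phenyl]tridecane-2,12-diol | O[C@@H](CCCCCCCCC[C@H](C)O)Cc1cc(OCc2ccccc2)cc(OCc2ccccc2)c1
F3 | step 8 | (2S,12S)-1-[3,5-bis(benzyloxy)phenyl]tridecane-2,12-diyl diacetate | CC(=O)O[C@@H](CCCCCCCCC[C@H](C)OC(C)=O)Cc1cc(OCc2ccccc2)cc(OCc2ccccc2)c1
F4 | step 9 | (2S,12S)-1-(3-ethoxy-5-hydroxyphenyl)tridecane-2,12-diol | O[C@@H](CCCCCCCCC[C@H](C)O)Cc1cc(O)cc(OCC)c1
F5 | step 9 | (2S,12S)-1-(3,5-dihydroxyphenyl)tridecane-2,12-diol | O[C@@H](CCCCCCCCC[C@H](C)O)Cc1cc(O)cc(O)c1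
F6 | step 9 | 5-[(2S,12S)-2,12-diacetoxytridecyl]-1,3-phenylene diacetate | CC(=O)O[C@@H](CCCCCCCCC[C@H](C)OC(C)=O)Cc1cc(OC(C)=O)cc(OC(C)=O)c1
F7 | step 11 | (2S,12S)-1-[3,5-bis(benzyloxy)-2-formylphenyl]tridecane-2,12-diyl diacetate | CC(=O)O[C@@H](CCCCCCCCC[C@H](C)OC(C)=O)Cc1cc(OCc2ccccc2)cc(OCc2ccccc2)c1C=O
F8 | step 11 | 2,4-bis(benzyloxy)-6-[(2S,12S)-2,12-diacetoxytridecyl]benzoic acid | CC(=O)O[C@@H](CCCCCCCCC[C@H](C)OC(C)=O)Cc1cc(OCc2ccccc2)cc(OCc2ccccc2)c1C(=O)O
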